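## Retrosynthetic overview

1. Target 20 comes from its 3-O-silyl ether 19 by desilylation.
2. 19 comes from 16 by forming C4a–C5, so ring A is made last. The route rests on ring A (C4a, C5, C6, C7, C8, C8a) being a 2-acylphloroglucinol, with oxygen on C5, C7 and C8a and the acyl carbon C4 on C4a. It unfolds to the chain C4–C4a–C8a–C8–C7–C6–C5, in which the ring C enol ether O1–C8a=C4a masks the C8a carbonyl, a methyl enol ether masks the C7 carbonyl, and the prenyl group already sits on C8.
3. 16 comes from lactone enol ether 9 and ester 13: the γ-carbon of the prenylated methoxy enoate adds to the lactone carbonyl (C8a–C8 bond), and acid turns the lactone enol ether into the ring C dihydropyranone.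
4. 9 comes from glycidate 1 by benzylic opening with inversion (sets C2; C3 is the glycidate α-carbon), two-carbon extension with 4, lactonisation and O-methylation. 13 comes from 10 and 11.
5. Ring order: ring B is bought as phenyl, ring C is built second (lactone, then dihydropyranone), ring A last.

Key step: step 8

Remark on numbering: atoms of 15 to 20 carry flavanone numbers (O1, C2, C3, C4, C4a, C5 to C8, C8a).

Remark on the cyclisation substrate: 16 is carried as the C8–H tautomer with the enoate double bond at C6=C7 (both C8 epimers), because the fragment union delivers this form; loss of the C8 proton gives the same delocalised anion that the C7=C8 isomer would give by loss of a C6 proton, so neither the tautomer nor the C8 configuration affects step 8.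

## Route

Step 1
Reactants: 1 methyl (2R,3S)-3-phenyloxirane-2-carboxylate
Product: 2 methyl (2R,3R)-2-hydroxy-3-(naphthalen-2-ylmethoxy)-3-phenylpropanoate
Conditions: naphthalen-2-ylmethanol (3 equiv), BF3·OEt2 (0.2 equiv), CH2Cl2, −20 → 0 °C
Reagents that add atoms: naphthalen-2-ylmethanol OCc1ccc2ccccc2c1
Why: Lewis-acid-catalysed SN2-type alcoholysis of the epoxide should occur at the benzylic carbon (the ester disfavours charge at the other carbon) and with inversion, turning 3S into 3R (later C2) while 2R (later C3) is untouched; the naphthylmethyl group is chosen because its alcohol tolerates BF3 and its ether is later cleaved oxidatively, and any syn diastereomer is separable.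

Step 2
Reactants: 2 methyl (2R,3R)-2-hydroxy-3-(naphthalen-2-ylmethoxy)-3-phenylpropanoate
Product: 3 methyl (2R,3R)-2-[(tert-butyldimethylsilyl)oxy]-3-(naphthalen-2-ylmethoxy)-3-phenylpropanoate
Conditions: TBSOTf, 2,6-lutidine, CH2Cl2, −78 → 0 °C
Reagents that add atoms: tert-butyldimethylsilyl triflate CC(C)(C)[Si](C)(C)OS(=O)(=O)C(F)(F)F
Why: Silylation of a secondary alcohol with a silyl triflate and a hindered base is fast at low temperature and leaves both stereocentres alone.

Step 3
Reactants: 3 methyl (2R,3R)-2-[(tert-butyldimethylsilyl)oxy]-3-(naphthalen-2-ylmethoxy)-3-phenylpropanoate; 4 tert-butyl acetate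
Product: 6 tert-butyl (4R,5R)-4-[(tert-butyldimethylsilyl)oxy]-5-(naphthalen-2-ylmethoxy)-3-oxo-5-phenylpentanoate, via lithium ester enolate 5 (not isolated)
Conditions: LiN(i-Pr)2 (2.3 equiv), 4 (2.4 equiv), THF, −78 °C; then 3, −78 → −40 °C; aq. NH4Cl
Reagents that add atoms: none
Why: Crossed Claisen condensation of a lithium ester enolate with the α-silyloxy methyl ester, in which the β-keto ester is held as its enolate until the quench, so the adjacent silyloxy centre should not epimerise.

Step 4
Reactants: 6 tert-butyl (4R,5R)-4-[(tert-butyldimethylsilyl)oxy]-5-(naphthalen-2-ylmethoxy)-3-oxo-5-phenylpentanoate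
Product: 8 (5R,6R)-5-[(tert-butyldimethylsilyl)oxy]-6-phenyloxane-2,4-dione, via hydroxy keto ester 7 (not isolated)
Conditions: DDQ, CH2Cl2/pH 7 buffer, 0 °C → rt; then PhMe, 105 °C
Reagents that add atoms: none
Why: DDQ oxidises the electron-rich naphthylmethyl ether selectively to free the benzylic hydroxyl, and heating the tert-butyl β-keto ester releases tert-butanol to give an acylketene that the δ-hydroxyl traps as the six-membered lactone (acylketene lactonisation), neutral conditions under which the silyl group should not migrate.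

Step 5
Reactants: 8 (5R,6R)-5-[(tert-butyldimethylsilyl)oxy]-6-phenyloxane-2,4-dione
Product: 9 (5R,6R)-5-[(tert-butyldimethylsilyl)oxy]-4-methoxy-6-phenyl-5,6-dihydro-2H-pyran-2-one
Conditions: Me2SO4, K2CO3, acetone, rt
Reagents that add atoms: dimethyl sulfate COS(=O)(=O)OC
Why: O-Alkylation of the enolate of a cyclic 1,3-dicarbonyl compound with the hard electrophile dimethyl sulfate gives the 4-methoxy-5,6-dihydro-2-pyranone, the usual outcome for such lactones.

Step 6
Reactants: 10 methyl (E)-3-methoxybut-2-enoate; 11 prenyl bromide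
Product: 13 methyl (E)-3-methoxy-7-methylocta-2,6-dienoate, via lithium dienolate 12 (not isolated)
Conditions: LiN(i-Pr)2, THF, −78 °C; then 11, DMPU, −78 → −20 °C
Reagents that add atoms: none
Why: Vinylogous (γ) alkylation, in which the base removes a proton from the methyl group cis to the ester and the 1,3-dioxygenated dienolate is alkylated by the allylic bromide at its terminal carbon with the E enol ether geometry kept.

Step 7
Reactants: 9 (5R,6R)-5-[(tert-butyldimethylsilyl)oxy]-4-methoxy-6-phenyl-5,6-dihydro-2H-pyran-2-one; 13 methyl (E)-3-methoxy-7-methylocta-2,6-dienoate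
Product: 16 methyl (2E)-4-[(2R,3R)-3-[(tert-butyldimethylsilyl)oxy]-4-oxo-2-phenyl-3,4-dihydro-2H-pyran-6-yl]-3-methoxy-7-methylocta-2,6-dienoate (both C8 epimers), via lithium dienolate 14 (not isolated), via lactol adduct 15 (not isolated)
Conditions: LiN(i-Pr)2 (2.1 equiv), 13 (2.2 equiv), THF, −78 °C; then 9, −78 → −40 °C; aq. NH4Cl; then 1 M HCl, THF, 0 °C
Reagents that add atoms: water O
Why: Vinylogous Claisen-type 1,2-addition of the dienolate γ-carbon to the lactone carbonyl gives a lactol, which cold dilute acid dehydrates and hydrolyses at the ring enol ether (Stork–Danheiser-type transposition) to the 2,3-dihydro-4H-pyran-4-one; the new sp3 centre C8 forms as both epimers and is erased in step 8, and the side-chain β-methoxy enoate and the silyl ether should survive the brief acid treatment.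

Step 8
Reactants: 16 methyl (2E)-4-[(2R,3R)-3-[(tert-butyldimethylsilyl)oxy]-4-oxo-2-phenyl-3,4-dihydro-2H-pyran-6-yl]-3-methoxy-7-methylocta-2,6-dienoate (both C8 epimers)
Product: 19 (2R,3R)-3-[(tert-butyldimethylsilyl)oxy]-5-hydroxy-7-methoxy-8-(3-methylbut-2-en-1-yl)-2-phenyl-2,3-dihydro-4H-chromen-4-one, via lithium trienolate 17 (not isolated), via cyclohexadienone 18 (not isolated)
Conditions: LiN(SiMe3)2 (1.1 equiv), THF, −78 °C → rt; aq. NH4Cl
Reagents that add atoms: none
Why: Proposed new method: one equivalent of base removes the C8 proton, which is vinylogous to both the C5 ester (through C6=C7) and the C4 ketone (through C4a=C8a) and so far more acidic than the α-silyloxy C3–H, giving the pentadienyl-type anion 17; in the form with the charge on the C4 oxygen, C4a is the α-carbon of a dienolate and C5 an intact enoate carbonyl, so C4a adds to C5, methoxide leaves and dienone 18 enolises (C4a–H to the C5 oxygen) to the aromatic ring. The closest known reaction is the biomimetic Claisen (Dieckmann-type) cyclisation of 3,5,7-triketo esters and their enol ethers to acylphloroglucinols, where the carbon between two carbonyls likewise acylates the terminal ester; new here is that the nucleophile is the α-carbon of a cyclic vinylogous ester reached through a doubly vinylogous carbanion. Ring A is the only ring closed, by a 6-(enolexo)-exo-trig closure over C4a–C8a–C8–C7–C6–C5, and no stereocentre is formed. C2 and C3 are carried through because C3 is never deprotonated and the released methoxide converts the product at once into its C5 phenoxide, a vinylogous carboxylate that lowers the acidity of C3–H and so guards against ring opening. The step needs C-acylation at C4a over all other modes, and the substrate secures it: O1 is locked in ring C, so neither O-acylation to an α-pyrone nor aldol closure of C6 onto C4 (a bridged ring) is open, and the E enoate holds C5 cis to C8 so the ester reaches C4a once the anion adopts the U shape. Aromatisation to a weakly basic phenoxide should make the closure irreversible and draw the crowded reactive conformer through.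

Step 9
Reactants: 19 (2R,3R)-3-[(tert-butyldimethylsilyl)oxy]-5-hydroxy-7-methoxy-8-(3-methylbut-2-en-1-yl)-2-phenyl-2,3-dihydro-4H-chromen-4-one
Product: 20 (2R,3R)-3,5-dihydroxy-7-methoxy-8-(3-methylbut-2-en-1-yl)-2-phenyl-2,3-dihydro-4H-chromen-4-one
Conditions: HF·pyridine, THF/pyridine, 0 °C → rt
Reagents that add atoms: none
Why: Fluoride cleavage of the silyl ether in a pyridine-buffered, non-basic medium, in which the trans-dihydroflavonol should neither epimerise nor open to a chalcone and the prenyl group has no ortho phenol to cyclise onto.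

## Compound list

1 | methyl (2R,3S)-3-phenyloxirane-2-carboxylate (methyl (2R,3S)-3-phenylglycidate) | COC(=O)[C@@H]1O[C@H]1c1ccccc1 | starting material
2 | methyl (2R,3R)-2-hydroxy-3-(naphthalen-2-ylmethoxy)-3-phenylpropanoate | COC(=O)[C@H](O)[C@H](OCc1ccc2ccccc2c1)c1ccccc1 | intermediate
3 | methyl (2R,3R)-2-[(tert-butyldimethylsilyl)oxy]-3-(naphthalen-2-ylmethoxy)-3-phenylpropanoate | COC(=O)[C@H](O[Si](C)(C)C(C)(C)C)[C@H](OCc1ccc2ccccc2c1)c1ccccc1 | intermediate
4 | tert-butyl acetate | CC(=O)OC(C)(C)C | starting material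
5 | lithium enolate of tert-butyl acetate (formed in the flask) | [Li+].C=C([O-])OC(C)(C)C | intermediate
6 | tert-butyl (4R,5R)-4-[(tert-butyldimethylsilyl)oxy]-5-(naphthalen-2-ylmethoxy)-3-oxo-5-phenylpentanoate | CC(C)(C)OC(=O)CC(=O)[C@H](O[Si](C)(C)C(C)(C)C)[C@H](OCc1ccc2ccccc2c1)c1ccccc1 | intermediate
7 | tert-butyl (4R,5R)-4-[(tert-butyldimethylsilyl)oxy]-5-hydroxy-3-oxo-5-phenylpentanoate (formed in the flask) | CC(C)(C)OC(=O)CC(=O)[C@H](O[Si](C)(C)C(C)(C)C)[C@H](O)c1ccccc1 | intermediate
8 | (5R,6R)-5-[(tert-butyldimethylsilyl)oxy]-6-phenyloxane-2,4-dione (in equilibrium with its 4-hydroxy-5,6-dihydro-2H-pyran-2-one enol) | O=C1CC(=O)[C@H](O[Si](C)(C)C(C)(C)C)[C@@H](c2ccccc2)O1 | intermediate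
9 | (5R,6R)-5-[(tert-butyldimethylsilyl)oxy]-4-methoxy-6-phenyl-5,6-dihydro-2H-pyran-2-one | O=C1C=C(OC)[C@H](O[Si](C)(C)C(C)(C)C)[C@@H](c2ccccc2)O1 | intermediate
10 | methyl (E)-3-methoxybut-2-enoate | CO/C(C)=C/C(=O)OC | starting material
11 | prenyl bromide (1-bromo-3-methylbut-2-ene) | CC(C)=CCBr | starting material
12 | lithium dienolate of 10, deprotonated at C4 (formed in the flask) | [Li+].C=C(OC)C=C([O-])OC | intermediate
13 | methyl (E)-3-methoxy-7-methylocta-2,6-dienoate | CO/C(CCC=C(C)C)=C/C(=O)OC | intermediate
14 | lithium dienolate of 13, deprotonated at C4 (formed in the flask) | [Li+].COC(=CCC=C(C)C)C=C([O-])OC | intermediate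
15 | methyl (2E)-4-[(5R,6R)-5-[(tert-butyldimethylsilyl)oxy]-2-hydroxy-4-methoxy-6-phenyl-5,6-dihydro-2H-pyran-2-yl]-3-methoxy-7-methylocta-2,6-dienoate, epimers at the lactol carbon and at C8 (formed in the flask) | CO/C(=C/C(=O)OC)C(CC=C(C)C)C1(O)C=C(OC)[C@H](O[Si](C)(C)C(C)(C)C)[C@@H](c2ccccc2)O1 | intermediate
16 | methyl (2E)-4-[(2R,3R)-3-[(tert-butyldimethylsilyl)oxy]-4-oxo-2-phenyl-3,4-dihydro-2H-pyran-6-yl]-3-methoxy-7-methylocta-2,6-dienoate, both C8 epimers | CO/C(=C/C(=O)OC)C(CC=C(C)C)C1=CC(=O)[C@H](O[Si](C)(C)C(C)(C)C)[C@@H](c2ccccc2)O1 | intermediate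
17 | lithium trienolate of 16, deprotonated at C8, drawn with the charge on the C4 oxygen (formed in the flask) | [Li+].CO/C(=C/C(=O)OC)C(CC=C(C)C)=C1C=C([O-])[C@H](O[Si](C)(C)C(C)(C)C)[C@@H](c2ccccc2)O1 | intermediate
18 | (2R,3R)-3-[(tert-butyldimethylsilyl)oxy]-7-methoxy-8-(3-methylbut-2-en-1-yl)-2-phenyl-2,3-dihydro-4H-chromene-4,5(4aH)-dione, C4a epimers (formed in the flask) | COC1=CC(=O)C2C(=O)[C@H](O[Si](C)(C)C(C)(C)C)[C@@H](c3ccccc3)OC2=C1CC=C(C)C | intermediate
19 | (2R,3R)-3-[(tert-butyldimethylsilyl)oxy]-5-hydroxy-7-methoxy-8-(3-methylbut-2-en-1-yl)-2-phenyl-2,3-dihydro-4H-chromen-4-one | COc1cc(O)c2c(c1CC=C(C)C)O[C@H](c1ccccc1)[C@@H](O[Si](C)(C)C(C)(C)C)C2=O | intermediate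
20 | (2R,3R)-3,5-dihydroxy-7-methoxy-8-(3-methylbut-2-en-1-yl)-2-phenyl-2,3-dihydro-4H-chromen-4-one | COc1cc(O)c2c(c1CC=C(C)C)O[C@H](c1ccccc1)[C@@H](O)C2=O | target

## Step count and risks

Total steps: 9. Longest linear sequence: 8 (steps 1, 2, 3, 4, 5, 7, 8, 9); step 6 is the one-step side branch.

**Step 8 (key step).**
- What may go wrong: the anion may be too stabilised to acylate itself, since the charge is shared with the ester and lowers the electrophilicity of C5, and the U-shaped conformer needed for closure is the most crowded one. The anion could then persist to the quench, or on forcing ring C could open through deprotonation at C3 and loss of O1.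
- Fallback (known chemistry, sets out from 1, returns at 20): ring A is bought and ring C is closed by the established chalcone-epoxide route.
  - Ester 1 is converted with MeNH(OMe)·HCl and i-PrMgCl into the Weinreb amide (2R,3S)-N-methoxy-N-methyl-3-phenyloxirane-2-carboxamide F1.
  - 5-Methoxyresorcinol is protected with chloromethyl methyl ether and i-Pr2NEt as 1-methoxy-3,5-bis(methoxymethoxy)benzene F2, which n-BuLi lithiates between the two acetal oxygens to [4-methoxy-2,6-bis(methoxymethoxy)phenyl]lithium F3.
  - Acylation of F3 with F1 gives the epoxy ketone [4-methoxy-2,6-bis(methoxymethoxy)phenyl][(2R,3S)-3-phenyloxiran-2-yl]methanone F4.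
  - HCl in methanol removes both acetals, and a freed phenol opens the epoxide at the benzylic carbon with inversion to give (2R,3R)-3,5-dihydroxy-7-methoxy-2-phenyl-2,3-dihydro-4H-chromen-4-one F5.
  - O-Alkylation of the C5 phenol with 11 and K2CO3 in acetone gives (2R,3R)-3-hydroxy-7-methoxy-5-[(3-methylbut-2-en-1-yl)oxy]-2-phenyl-2,3-dihydro-4H-chromen-4-one F6.
  - A para-Claisen–Cope rearrangement catalysed by tris(6,6,7,7,8,8,8-heptafluoro-2,2-dimethyloctane-3,5-dionato)europium, Eu(fod)3, moves the prenyl group from O5 through C6 to C8 and gives 20.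

**Step 7.**
- What may go wrong: proton transfer may outrun addition. The dienolate can remove the C5 proton of lactone 9, after which the ring carboxylate is expelled and the lactone opens. The deactivated vinylogous carbonate carbonyl may also add slowly, or be attacked in a conjugate sense at the methoxy-bearing carbon.
- Fallback (known chemistry, sets out from 13 and 3, returns at 16): the fragments are joined at C4–C4a instead of C8a–C8.
  - Dienolate 14 is acetylated at its γ-carbon with N-methoxy-N-methylacetamide to give methyl (2E)-4-acetyl-3-methoxy-7-methylocta-2,6-dienoate F7.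
  - Two equivalents of LiN(i-Pr)2 convert F7 into the dilithium dianion of F7 F8 (first the C8 proton, then an acetyl proton).
  - F8 is acylated at its terminal carbon by ester 3, as in the ester acylation of β-diketone and β-keto ester dianions, to give methyl (2E)-4-{(4R,5R)-4-[(tert-butyldimethylsilyl)oxy]-5-(naphthalen-2-ylmethoxy)-3-oxo-5-phenylpentanoyl}-3-methoxy-7-methylocta-2,6-dienoate F9.
  - DDQ removes the naphthylmethyl group to give methyl (2E)-4-{(4R,5R)-4-[(tert-butyldimethylsilyl)oxy]-5-hydroxy-3-oxo-5-phenylpentanoyl}-3-methoxy-7-methylocta-2,6-dienoate F10.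
  - Catalytic p-toluenesulfonic acid closes the δ-hydroxy diketone onto the C8a carbonyl and dehydrates the hemiketal to 16.

**Step 6.**
- What may go wrong: alkylation may occur at the α-carbon of the dienolate instead of the γ-carbon, and proton exchange between product and dienolate may lead to a second alkylation.
- Fallback (known chemistry, sets out from 11, returns at 13): the dianion of methyl acetoacetate (NaH, then n-BuLi) is alkylated at its terminal carbon with 11 to give methyl 7-methyl-3-oxooct-6-enoate F11. Trimethyl orthoformate with catalytic H2SO4 in methanol then converts the β-keto ester into the E methyl enol ether 13.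

Further compounds
F1 | step 8 | (2R,3S)-N-methoxy-N-methyl-3-phenyloxirane-2-carboxamide | CON(C)C(=O)[C@@H]1O[C@H]1c1ccccc1
F2 | step 8 | 1-methoxy-3,5-bis(methoxymethoxy)benzene | COCOc1cc(OC)cc(OCOC)c1
F3 | step 8 | [4-methoxy-2,6-bis(methoxymethoxy)phenyl]lithium | [Li]c1c(OCOC)cc(OC)cc1OCOC
F4 | step 8 | [4-methoxy-2,6-bis(methoxymethoxy)phenyl][(2R,3S)-3-phenyloxiran-2-yl]methanone | COCOc1cc(OC)cc(OCOC)c1C(=O)[C@@H]1O[C@H]1c1ccccc1
F5 | step 8 | (2R,3R)-3,5-dihydroxy-7-methoxy-2-phenyl-2,3-dihydro-4H-chromen-4-one | COc1cc(O)c2c(c1)O[C@H](c1ccccc1)[C@@H](O)C2=O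
F6 | step 8 | (2R,3R)-3-hydroxy-7-methoxy-5-[(3-methylbut-2-en-1-yl)oxy]-2-phenyl-2,3-dihydro-4H-chromen-4-one | COc1cc(OCC=C(C)C)c2c(c1)O[C@H](c1ccccc1)[C@@H](O)C2=O
F7 | step 7 | methyl (2E)-4-acetyl-3-methoxy-7-methylocta-2,6-dienoate | CO/C(=C/C(=O)OC)C(CC=C(C)C)C(C)=O
F8 | step 7 | dilithium dianion of F7 | [Li+].[Li+].CO/C(=C/C(=O)OC)[C-](CC=C(C)C)C(=C)[O-]
F9 | step 7 | methyl (2E)-4-{(4R,5R)-4-[(tert-butyldimethylsilyl)oxy]-5-(naphthalen-2-ylmethoxy)-3-oxo-5-phenylpentanoyl}-3-methoxy-7-methylocta-2,6-dienoate | CO/C(=C/C(=O)OC)C(CC=C(C)C)C(=O)CC(=O)[C@H](O[Si](C)(C)C(C)(C)C)[C@H](OCc1ccc2ccccc2c1)c1ccccc1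
F10 | step 7 | methyl (2E)-4-{(4R,5R)-4-[(tert-butyldimethylsilyl)oxy]-5-hydroxy-3-oxo-5-phenylpentanoyl}-3-methoxy-7-methylocta-2,6-dienoate | CO/C(=C/C(=O)OC)C(CC=C(C)C)C(=O)CC(=O)[C@H](O[Si](C)(C)C(C)(C)C)[C@H](O)c1ccccc1
F11 | step 6 | methyl 7-methyl-3-oxooct-6-enoate | COC(=O)CC(=O)CCC=C(C)C
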